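Whatever the rates, each partner that leaves the solid reagent ends as target or decomposed reagent, so the charge of solid reagent, the limiting reagent at 0.350 M against less than the 0.50 M of solid substrate, caps target at 70.0%.

    dissolved substrate + partner → target (k1 = 0.00125 L mol⁻¹ s⁻¹)
    solid substrate ⇌ dissolved substrate, rate k2*(cs2 - [dissolved substrate]) while solid is left; crystals form when [dissolved substrate] > cs2 (cs2 = 0.29 M, k2 = 1.73 × 10⁻⁴ s⁻¹)
    partner → decomposed reagent (k3 = 5.84 × 10⁻⁵ s⁻¹)
    solid reagent ⇌ partner, rate k4*(cs4 - [partner]) while solid is left; crystals form when [partner] > cs4 (cs4 = 0.19 M, k4 = 1.11 × 10⁻⁴ s⁻¹)

solid substrate 0.50 M; solid reagent 0.700 equiv; time 25 h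

* target at 25 h, in percent of the solid substrate charged
* the change that raises the amount of target at 25 h, in percent of the solid substrate charged most ("none" if none brings more than 2 percentage points) (Wednesday's / Monday's / Tuesday's / Thursday's / none)
* amount of target at 25 h, in percent of the solid substrate charged, after Wednesday's

- Wednesday's: doubling the solubility in step 2, all else as stated
- Monday's: doubling the solubility in step 4, all else as stated
- Tuesday's: doubling the dissolution coefficient of step 2, all else as stated
- Thursday's: doubling the dissolution coefficient of step 4, all else as stated

Which numbers must be good? An error in the charge of solid reagent passes whole into target, since target is that charge times the part of partner caught by the coupling with dissolved substrate rather than lost to decay. The time can be off widely: with [dissolved substrate] put at its solubility for a first figure, [partner] rests where delivery meets coupling and decay, at 0.0397 M, so the charge enters in about 5.83 h, shorter than the run of 25 h. The constants of the partner's dissolution must be known as well: they set [partner], and with it a loss coefficient of dissolved substrate of 4.96 × 10⁻⁵ s⁻¹, which is 28.6% of the substrate's dissolution coefficient 1.73 × 10⁻⁴ s⁻¹.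

They enter one balance together with the substrate's solubility and dissolution coefficient and the two rate constants. Dissolution balanced against coupling puts [dissolved substrate] near 0.225 M, and the capture share, a selectivity: coupling rate of partner over coupling plus decay, is 82.8%. A relative error in the ratio of those rates reaches target reduced to 17.2% of its size. I commit to 58.0%. Putting each change through the same balance, the highest level comes with Wednesday's, at 0.496 M. That level ignores the substrate spent as target, so my 64.0% leans high.

The forecast gave 55% (51% to 59%), Wednesday's, and 59% (55% to 63%), holding that “Doubling the substrate solubility raises that dissolved level the most”; my first figure stands above its number.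

The flask gives 55.9%, and Wednesday's brings 4.2 percentage points, to 60.1%. Target already stood at 55.9% after 12.5 h and still at 55.9% after 50.0 h. Read back against the cap, the capture share is 79.9%, which corresponds to an effective [dissolved substrate] of 0.186 M.

In the neighbour flask with 0.170 equiv of solid reagent, the capture share I reckoned gives 14.1% of target. The simulation gives 12.9%.

The rate constants were drawn at random within sensible limits, and the outcome is calculated.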